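At 0.667 h the alpha run held more target than the eta run, 44.1 % against 29.4 %, on about twice the second catalyst. Yet the share of over-reaction product in over-reaction product plus target stood at 29.2 % against 32.7 %. So I kept the flask's charges and decided when to take it off by what the clock does to that share.

common to all: free catalyst 0.087 mol%
- eta: starting material 0.10 M; reagent 1.5 equiv; second catalyst 3.6 mol%; run made earlier
- alpha: starting material 0.10 M; reagent 1.5 equiv; second catalyst 8.1 mol%; run made earlier
- epsilon: starting material 0.20 M; reagent 1.5 equiv; second catalyst 5.4 mol%; run made earlier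
- flask: starting material 0.10 M; reagent 1.50 equiv; second catalyst 5.4 mol%; time 6.0 h

| run | time / h | over-reaction product / % | target / % |
|---|---|---|---|
| eta | 0.667 | 14.3 | 29.4 |
| eta | 1.33 | 28.2 | 26.1 |
| eta | 2.00 | 38.5 | 19.3 |
| eta | 3.00 | 46.3 | 12.6 |
| eta | 4.00 | 50.5 | 7.9 |
| eta | 5.00 | 53.0 | 5.5 |
| alpha | 0.417 | 9.8 | 37.8 |
| alpha | 0.667 | 18.2 | 44.1 |
| alpha | 0.833 | 22.7 | 44.0 |
| alpha | 1.33 | 34.1 | 39.8 |
| alpha | 2.00 | 42.7 | 32.3 |
| alpha | 3.00 | 50.4 | 25.8 |
| alpha | 5.00 | 59.3 | 17.3 |
| epsilon | 1.00 | 42.3 | 47.8 |
| epsilon | 2.00 | 51.9 | 40.4 |
| epsilon | 3.00 | 54.9 | 37.1 |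
| epsilon | 4.00 | 56.7 | 35.3 |
| epsilon | 5.00 | 57.5 | 34.3 |

(readings scatter by 0.3 percentage points)

- steps under discussion: reagent + target -> over-reaction product; second catalyst -> spent catalyst A; starting material + free catalyst -> free catalyst + open intermediate; second catalyst + open intermediate <-> catalyst intermediate; reagent + catalyst intermediate -> second catalyst + target; second catalyst -> spent catalyst B

- share of over-reaction product in over-reaction product plus target at 4.0 min
- share of over-reaction product in over-reaction product plus target at 30 min
- share of over-reaction product in over-reaction product plus target at 6.0 h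

Each target costs one reagent and each over-reaction product costs two, so I reckoned the reagent left from those readings. Late in the eta and alpha runs I divided the gain of over-reaction product per hour by the mean target and by the fraction of reagent left. That gave a pseudo-first-order constant at charged reagent, k, of 1.33 h⁻¹ in eta and 1.65 h⁻¹ in alpha, and I took the mean, 1.49 h⁻¹.

For the start I assumed that target climbs with the square of time, and then the ratio of over-reaction product to target is k times the time, divided by 3. I therefore carried g, the early share gained per hour, equal to k divided by 3: 0.498 h⁻¹. It gives 20.7 % at alpha's first reading, which read 20.6 %, but at 0.667 h it gives 33.2 % against the 29.2 % read in alpha, so I trusted it early. For the flask I reckoned 3.32 % at 4.0 min, and with less trust 24.9 % at 30 min: any target wanted has to come off early.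

The forecast gave 3.8 %, 24 % and 88 %, and said of the plateau: “This is catalyst death, not starting material exhaustion”.

The flask gave 3.52 %, 24.4 % and 87.8 %.

    reagent + target → over-reaction product (k = 0.00285 M⁻¹ s⁻¹)
    second catalyst → spent catalyst A (k = 4.84 × 10⁻⁷ s⁻¹)
    starting material + free catalyst → free catalyst + open intermediate (k = 12.6 M⁻¹ s⁻¹)
    second catalyst + open intermediate ⇌ catalyst intermediate (K = 0.414 M⁻¹, k = 1.47 M⁻¹ s⁻¹)
    reagent + catalyst intermediate → second catalyst + target (k = 5.20 M⁻¹ s⁻¹)
    second catalyst → spent catalyst B (k = 4.83 × 10⁻⁴ s⁻¹)

In the flask the half-life of target against over-reaction, reagent taken as charged, was 0.45 h, short against the 6.0 h. Target stood at 35.8 % after 0.600 h and at 8.29 % after 6.00 h, beside 59.8 % of over-reaction product. A neighbour flask at 0.025 M of starting material, same equivalents, has a quarter of the reagent concentration, so g scaled by that fraction predicts a share of 0.829 % at 4.0 min, and that flask gave 0.871 %.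

The numbers in the tables are calculated on assumed constants, noise included.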